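1. Slowness is the first suspicion, but the north run stands flat from 1.04 d, so something ends that run early.

the same everywhere: left-handed substrate 28 mM; right-handed substrate 28 mM

| flask | partner | protic impurity | catalyst | remark | time |
|---|---|---|---|---|---|
| south | 11 mM | 5.6 mM | 28 µM | run made earlier |  |
| north | 45 mM | 5.6 mM | 28 µM | run made earlier |  |
| east | 22.4 mM | 5.6 mM | 56 µM | run made earlier |  |
| flask | 22.4 mM | 5.60 mM | 28 µM |  | 8.0 d |

| run | time / d | right-handed substrate / % | left-handed substrate / % | left-handed product / % |
|---|---|---|---|---|
| south | 0.833 | 47.6 | 42.6 | 8.7 |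
| south | 1.67 | 46.5 | 42.2 | 6.7 |
| south | 3.00 | 47.0 | 43.4 | 7.4 |
| south | 4.00 | 46.3 | 41.7 | 9.1 |
| south | 5.00 | 46.6 | 42.0 | 7.3 |
| south | 6.00 | 47.1 | 42.5 | 8.6 |
| north | 0.333 | 42.9 | 35.1 | 16.5 |
| north | 1.04 | 42.3 | 32.9 | 16.4 |
| north | 1.67 | 42.7 | 33.7 | 16.8 |
| north | 3.00 | 43.2 | 32.9 | 17.1 |
| north | 4.00 | 41.9 | 33.6 | 16.7 |
| north | 5.00 | 41.7 | 31.9 | 16.6 |
| north | 6.00 | 42.4 | 32.8 | 17.7 |
| east | 0.625 | 42.9 | 32.6 | 15.3 |
| east | 1.67 | 42.4 | 34.7 | 14.3 |
| east | 3.00 | 43.1 | 35.0 | 15.9 |
| east | 5.00 | 42.7 | 35.4 | 16.0 |
| east | 6.00 | 42.6 | 34.7 | 16.0 |

(each reading ± 1 percentage point)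

- catalyst is single-handed; left-handed substrate and right-handed substrate are mirror images of each other, charged as a racemate, each of them at the stated concentration
- the analysis behind the earlier runs scatters by 1 percentage point, standard deviation

- whether the excess of right-handed substrate over left-handed substrate among what is left of the two reaches 98% by 8.0 d (no / yes)
- the highest excess of right-handed substrate over left-handed substrate among what is left of the two up to 8.0 d

2. Substrate consumed, X, from the mean readings: south 6.02 mM, north 13.6 mM, east 12.8 mM.

3. Dead catalyst? Then turnovers would match, but north gives 486 and east 228.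

4. Impurity? At one partner per substrate consumed, north wastes 31.4 mM of partner, more than its 5.6 mM of impurity. The useful share of partner falls from 54.7% in south to 30.2% in north, which suggests a loss second-order in partner.

5. Taking a catalysed loss first-order in [partner] against that second-order loss, dX/d[partner] = −λ/(λ + [partner]). Integrated, X = λ ln(1 + [partner]/λ) at the charge. Here λ, the crossover concentration, is the [partner] at which both losses are equal, and it scales with [catalyst] at fixed substrate. North gives λ = 6.70 mM.

6. Objection: substrate depletion and impurity are ignored. East, with doubled λ, is predicted at 13.2 mM, which is 0.73 percentage points of the charge high, against a scatter of 1 point per reading. The rule survives, perhaps reading slightly high.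

7. The asked flask has north's 28 µM of catalyst and north's substrate charge, so it takes north's λ, and X = 9.84 mM, a conversion c of 17.6%. The north means give a selectivity factor s = 2.49. At small conversion the excess is about (s−1)/(s+1)·ln(1/(1−c)) = 8.23%, less than 98%.

8. The forecast says no and 11%: “The substrates stop falling early in every run and then stay flat, so these are plateaus, not slow kinetics.” It agrees on the 98% question, and the excess reckoned in step 7 is lower.

9. The flask gives no and 8.40%.

    partner ⇌ dormant form (K = 0.800, k = 1.49 /h)
    partner + catalyst + right-handed substrate → catalyst + right-handed product (k = 3.64 × 10⁵ /M²/h)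
    partner + protic impurity → quenched reagent (k = 22.5 /M/h)
    partner + catalyst + left-handed substrate → catalyst + left-handed product (k = 9.04 × 10⁵ /M²/h)
    2 partner → self-condensation product (k = 88.2 /M/h)

Against 9.84 mM from λ, the flask turned 9.89 mM into both products, and its excess of 8.40% stands against 8.23%. At the start of the asked flask the route to left-handed product uses partner at 0.18 of the rate of self-condensation, and by 0.0273 d that ratio is 1.0.

In the same flask with 0.11 mM of catalyst, λ becomes 26.3 mM, so X = 16.2 mM and the excess about 14.6%. The computed neighbour turns 15.6 mM and reaches 14.2%, still below 98%.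

The numbers in the tables were computed with made-up constants; the scatter is artificial.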